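The readings are calculated for an exercise; noise was put on by code.

| flask | starting material | partner | remark | time |
|---|---|---|---|---|
| maple | 0.10 M | 0.12 M | the very flask that is asked about, followed so far |  |
| oak | 0.067 M | 0.12 M | run made earlier |  |
| flask | 0.10 M | 0.120 M |  | 4.0 min |

maple run (percent of the starting material charged)

| time / s | starting material / % | single product / % |
|---|---|---|
| 12.0 | 27.6 | 11.1 |
| 25.0 | 26.5 | 7.9 |
| 40.0 | 25.5 | 6.4 |
| 50.0 | 24.3 | 6.7 |

oak run (percent of the starting material charged)

| time / min | starting material / % | single product / % |
|---|---|---|
| 0.667 | 7.8 | 4.4 |
| 1.33 | 6.9 | 3.7 |
| 2.00 | 6.6 | 4.5 |
| 3.00 | 6.3 | 3.8 |

(each reading ± 0.3 percentage points)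

- amount of starting material at 4.0 min, in percent of the starting material charged
- amount of single product at 4.0 min, in percent of the starting material charged
- amount of double product at 4.0 min, in percent of the starting material charged
- amount of triple product at 4.0 min, in percent of the starting material charged

- the analysis behind the earlier runs scatters by 0.3 percentage points, standard deviation

- Amounts first: this flask, followed as the maple run, holds 120% of partner per starting material charged, and each addition takes one partner.
- Starting material loses 72 percentage points in the first 12.0 s, then 3.3 points in the next 38.0 s, a far faster fall at first, so the burst is reckoned as closed at the first reading, with partner as limiting reagent.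
- Of the partner charged, 39.7% is then reckoned as going beyond first additions: this is the second-addition share, the partner beyond one per reacted starting material, over the partner charged.
- Times the charge ratio, the share gives 47.6% of the starting material charged for double product plus twice triple product, so the reckoning here puts double product a little under that.
- The forecast says 21.5% starting material, 5.8% single product, 65% double product and 7.7% triple product: “Simple one-partner-per-step stoichiometry fails”. Its double product stands above this reckoning.
- The flask gives 17.0% starting material, 3.19% single product, 46.3% double product and 2.18% triple product.

    starting material + partner → single product + by-product (k = 7.60 M⁻¹ s⁻¹)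
    partner + single product → double product + by-product (k = 18.0 M⁻¹ s⁻¹)
    partner + double product → triple product + by-product (k = 0.630 M⁻¹ s⁻¹)
    single product ⇌ isomer of the product (K = 1.20, k = 0.0600 s⁻¹)
    starting material + single product → side product (k = 0.430 M⁻¹ s⁻¹)

- In this flask, starting material's half-life by the first addition alone, 0.76 s as charged, is far shorter than single product's 0.41 min by the side path. Partner stands at 0% by 0.400 min, and from then to 4.00 min double product holds at 46.3% while side product climbs from 7.98% to 27.2%. Double product plus twice triple product comes to 50.7%, against the share's 47.6%.
- The neighbour with 0.17 M of starting material has less partner per starting material than the maple run, and the maple share, carried there as a trial, gives 28.0% for double product plus twice triple product. That neighbour holds 22.7% double product and 0.492% triple product, which by the same count make 23.7%, less than the trial gave.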